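**Remark (assumption):** the target SMILES carries no descriptor for the C6–C8'' axis, so the route is planned for the racemic atropisomer. Compounds 1, 3 and 5 are taken as commercially available.

## Structural features

The target is a biflavone without stereocentres. An acacetin unit (ring A with 5-OH and 7-OH, pyranone ring C, ring B with 4'-OMe) and a genkwanin unit (5''-OH, 7''-OMe, 4'''-OH) are joined by one bond between the two rings A, from C6 to C8''. This bond is an axis with four ortho substituents (O5 and O7 on one side, O7'' and the ring oxygen O1'' through C8a'' on the other), so it is hindered and should be configurationally stable. Both rings A are phloroglucinol-type and nucleophilic at C6 and C8 alike, so an intermolecular union has four candidate carbons and only one correct pairing. The two methyl ethers sit on different halves at non-equivalent oxygens (O4' and O7''), so they cannot be introduced at the end by methylating a hexaphenol. Fragile points are the pyranone rings, which open in hot aqueous alkali and can isomerise by ring opening and reclosure in hot strong acid (which would exchange C6 and C8 linkages), and the electron-rich free phenols. The real difficulty is therefore the regiodefined, hindered C6–C8'' bond together with the unsymmetrical O-substitution around it. The key step exploits three facts about O5: C6 is its only unsubstituted ortho carbon (the other neighbour is C4a), it lies peri to the C4 carbonyl, and across the axis it faces O7'', which carries a methyl group. The O5–H/O7''–CH3 pair is thus read as an opened O5–CH2–O7'' acetal whose seven-membered ring can only be closed at C6.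

## Logic of the disconnections

**15 to 14.** The phenols O7–H, O4'''–H and O5''–H are traced back to two benzyl ethers and one methyl ether (forward: cleavage of O7–CH2Ph, O4'''–CH2Ph and O5''–CH3). The reason is that these three oxygens must be inert during bridge formation and coupling. The gain is one common deprotection at the end. The demand is that the forward step spares the 4'-O- and 7''-O-methyl groups, which have no neighbouring carbonyl, while the 5''-O-methyl group is activated by chelation to C4''=O.

**14 to 13.** The methyl carbon on O7'' is reconnected to O5 (forward: the O5–CH2 bond is cut and the carbon takes up hydride). The reason is that the free O5–H and the methylated O7'' flank the axis and are the two halves of one formaldehyde acetal. The gain is a seven-membered ring that ties the two flavones together and makes the next cut intramolecular; none of the bridge atoms is wasted. The demand is cleavage at O5–CH2 and not at O7''–CH2, which the C4 carbonyl peri to O5 should secure by chelation.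

**13 to 12 (key disconnection).** The C6–C8'' bond is cut. This is the hardest bond: it is tetra-ortho-substituted and lies between two rings that each offer two nucleophilic positions. Within the bridge only C6 is ortho to O5, and C8'' is marked by iodine, so both ends are defined. The gain is large: the biaryl problem is reduced to the making of one acetal between two single flavones. The demand is closure of a seven-membered ring at a flanked C–H bond faster than reduction of the C–I bond. In one sentence: a formaldehyde acetal tying O5 of one flavone to O7'' of an 8''-iodinated second flavone is closed to the biaryl by intramolecular C–H arylation at C6. That sentence does not fit the customary cross-coupling of two separately activated flavones.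

**12 to 2 and 10 (through 11).** The O5–CH2 bond is cut. The reason is convergence: each half is a complete flavone, and the α-chloro ether 11 is reactive enough for the hydrogen-bonded, hindered O5. The demand is that 11 is generated without ring chlorination and used dry.

**10 to 9.** The O7''–CH2SMe bond is cut. The O,S-acetal is the stable precursor of 11. The demand is that the sulfide is installed after the iodination.

**9 to 8.** The C8''–I bond is cut. The bridge alone cannot distinguish C6'' from C8'' (both are ortho to O7''), so this end is defined by a halogen. The demand is iodination at C8'' and not at C6''.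

**8 to 6 (through 7).** The O1''–C2'' bond and the C2''=C3'' unsaturation of the pyranone are cut, and O7'' is masked as a methoxymethyl ether. The gain is an open-chain chalcone. The demand is ring closure through the only free phenol of 6.

**6 to 4 and 5.** The enone C=C bond (the future C2''–C3'') is cut by a retro-aldol. This gives an acetophenone and an aldehyde that already carries the protected 4'''-oxygen.

**4 to 3.** The O–CH2OMe bond is cut. Compound 3 already has the methyl ether at the future O5'' and two free phenols that differ by hydrogen bonding. The demand is selective protection of the phenol para to the acetyl group.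

**2 to 1.** The O7–CH2Ph bond is cut. Compound 1 already carries the 4'-O-methyl group. The demand is selectivity for O7 over the hydrogen-bonded O5.

## Other disconnections considered

**Alternative 1:** the first idea is to cut C6–C8'' between two separate, fully protected flavones. The forward step is a Suzuki–Miyaura coupling of the 6-iodide A1 with the 8''-boronate A2 to give the protected biflavone A3, followed by removal of the benzyl groups. Both partners must be activated beforehand by two regioselective halogenations and a borylation. The coupling would then have to build a tetra-ortho-substituted biaryl from a boronate flanked by two oxygens, for which protodeboronation is the expected competitor, and an iodide flanked by two benzyloxy groups. Nothing in the structure helps the two hindered carbons to meet. The step count is not lower than in the chosen plan, where the bridge brings the carbons together and only one partner is halogenated. This is also the route most chemists would draw first.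

**Alternative 2:** cut both pyranone rings first and the biaryl bond afterwards, at the stage of two acetophenones. The forward key step is a double flavone annulation on the biaryl diketone A4. The hindered biaryl bond still has to be made to reach A4, so the main difficulty is only moved. The two acetyl groups of A4 would have to be condensed with two different aromatic aldehydes although they are chemically almost identical. The two ring closures must also run in opposite senses, toward the phenol remote from the axis in one ring and toward the phenol next to the axis in the other. This requires six oxygens to be differentiated on A4, and the sequence is longer.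

**Alternative 3:** cut C6–C8'' between the two commercial, unprotected flavones. The forward step is an anodic (or chemical) dehydrogenative cross-coupling of 1 with genkwanin A5, which would give 15 in one step. The most easily oxidised site of A5 is the 4'''-phenol, which should direct bond formation to C3''' and not to C8''. In 1 the 7-phenol activates C6 and C8 almost equally, and homo-coupling of either partner is as easy as cross-coupling. The substitution pattern therefore does not explain the required selectivity, and protecting the 4'''-phenol would leave the C6/C8 and C6''/C8'' ambiguities. The bridge of the chosen plan removes exactly these ambiguities.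

Key step: step 8

## Route

**Step 1**
Reactants: 1 acacetin (5,7-dihydroxy-2-(4-methoxyphenyl)-4H-chromen-4-one)
Product: 2 7-(benzyloxy)-5-hydroxy-2-(4-methoxyphenyl)-4H-chromen-4-one
Conditions: BnBr (1.1 equiv), K2CO3, acetone, reflux
Reagents that add atoms: benzyl bromide, BrCc1ccccc1
Why: Williamson ether synthesis; the 7-OH is a vinylogous acid (para to C4=O) and is alkylated well before the 5-OH, which is held in a hydrogen bond to C4=O, so one equivalent of benzyl bromide should give the 7-monoether.

**Step 2**
Reactants: 3 1-(2,4-dihydroxy-6-methoxyphenyl)ethan-1-one (2',4'-dihydroxy-6'-methoxyacetophenone)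
Product: 4 1-[2-hydroxy-6-methoxy-4-(methoxymethoxy)phenyl]ethan-1-one
Conditions: MOMCl (1.1 equiv), K2CO3, acetone, 0 °C → rt
Reagents that add atoms: chloromethyl methyl ether, COCCl
Why: Williamson-type alkylation of the free 4'-OH; the 2'-OH is hydrogen-bonded to the acetyl group and should remain free for the later ring closure.

**Step 3**
Reactants: 4 1-[2-hydroxy-6-methoxy-4-(methoxymethoxy)phenyl]ethan-1-one; 5 4-(benzyloxy)benzaldehyde
Product: 6 (E)-3-[4-(benzyloxy)phenyl]-1-[2-hydroxy-6-methoxy-4-(methoxymethoxy)phenyl]prop-2-en-1-one
Conditions: KOH (50% aq.), EtOH, rt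
Reagents that add atoms: none
Why: Claisen–Schmidt (crossed aldol) condensation; the aldehyde has no α-hydrogen, and E1cB dehydration should give the conjugated E-enone.

**Step 4**
Reactants: 6 (E)-3-[4-(benzyloxy)phenyl]-1-[2-hydroxy-6-methoxy-4-(methoxymethoxy)phenyl]prop-2-en-1-one
Product: 8 2-[4-(benzyloxy)phenyl]-7-hydroxy-5-methoxy-4H-chromen-4-one, via 7-O-methoxymethyl flavone 7 (not isolated)
Conditions: I2 (10 mol%), DMSO, 120 °C; then 3 M HCl, MeOH, 60 °C
Reagents that add atoms: none
Why: Iodine-catalysed oxidative cyclisation of a 2'-hydroxychalcone (oxa-Michael closure, α-iodination and loss of HI, with DMSO regenerating iodine) through the only free phenol should give the pyranone with 5-OMe; acid methanolysis then removes the methoxymethyl group while the benzyl and methyl ethers persist.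

**Step 5**
Reactants: 8 2-[4-(benzyloxy)phenyl]-7-hydroxy-5-methoxy-4H-chromen-4-one
Product: 9 2-[4-(benzyloxy)phenyl]-7-hydroxy-8-iodo-5-methoxy-4H-chromen-4-one
Conditions: NIS (1.0 equiv), DMF, 0 °C → rt, dark
Reagents that add atoms: N-iodosuccinimide, O=C1CCC(=O)N1I
Why: Electrophilic aromatic iodination; 5,7-dioxygenated flavones with an alkylated O5 are attacked at C8, which here is ortho to the free 7-OH, para to 5-OMe and less crowded than C6 between two oxygens. One equivalent of NIS should limit a second iodination.

**Step 6**
Reactants: 9 2-[4-(benzyloxy)phenyl]-7-hydroxy-8-iodo-5-methoxy-4H-chromen-4-one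
Product: 10 2-[4-(benzyloxy)phenyl]-8-iodo-5-methoxy-7-[(methylsulfanyl)methoxy]-4H-chromen-4-one
Conditions: NaH, ClCH2SMe, NaI (cat.), DMF, 0 °C → rt
Reagents that add atoms: chloromethyl methyl sulfide, CSCCl
Why: Williamson etherification of the acidic 7-phenoxide (iodide activates the chloride by Finkelstein exchange) gives the methylthiomethyl ether, the storable precursor of the chloromethyl ether. It follows the iodination because the sulfide would not survive NIS.

**Step 7**
Reactants: 10 2-[4-(benzyloxy)phenyl]-8-iodo-5-methoxy-7-[(methylsulfanyl)methoxy]-4H-chromen-4-one; 2 7-(benzyloxy)-5-hydroxy-2-(4-methoxyphenyl)-4H-chromen-4-one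
Product: 12 7-(benzyloxy)-5-[({2-[4-(benzyloxy)phenyl]-8-iodo-5-methoxy-4-oxo-4H-chromen-7-yl}oxy)methoxy]-2-(4-methoxyphenyl)-4H-chromen-4-one (mixed formaldehyde acetal O5–CH2–O7''), via chloromethyl ether 11 (not isolated)
Conditions: SO2Cl2 (1.05 equiv), CH2Cl2, 0 °C, then evaporation; 2, NaH, DMF/THF, 0 °C → rt
Reagents that add atoms: sulfuryl chloride, O=S(=O)(Cl)Cl (its chlorine is carried by intermediate 11 and is lost again on the way to 12)
Why: Sulfuryl chloride converts the O,S-acetal into the aryloxymethyl chloride (chlorosulfonium formation and fragmentation), an α-chloro ether as reactive as chloromethyl methyl ether. It should alkylate the sodium 5-phenoxide of 2 in the way 5-O-methoxymethyl ethers of flavones are made, giving the unsymmetrical formaldehyde acetal.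

**Step 8**
Reactants: 12 7-(benzyloxy)-5-[({2-[4-(benzyloxy)phenyl]-8-iodo-5-methoxy-4-oxo-4H-chromen-7-yl}oxy)methoxy]-2-(4-methoxyphenyl)-4H-chromen-4-one
Product: 13 methylene-bridged biflavone: the C6–C8''-linked dimer of 7-(benzyloxy)-2-(4-methoxyphenyl)-4H-chromen-4-one and 2-[4-(benzyloxy)phenyl]-5-methoxy-4H-chromen-4-one whose O5 and O7'' are joined by one CH2 group (seven-membered 1,3-dioxepine ring C5–O5–CH2–O7''–C7''–C8''–C6; racemic)
Conditions: Pd(OAc)2 (10 mol%), PCy3·HBF4 (20 mol%), PivOH (30 mol%), K2CO3, Ag2CO3, DMA, 110 °C
Reagents that add atoms: none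
Why: Palladium-catalysed intramolecular direct arylation; the closest known reaction type is the cyclisation of aryl halides tethered through ether chains to an arene C–H bond, which forms six- and seven-membered biaryl rings. Zerovalent palladium inserts into the C8''–I bond, silver carbonate removes iodide and pivalate takes its place, and the divalent arylpalladium pivalate cleaves the C6–H bond by concerted metalation–deprotonation; reductive elimination from the eight-membered diarylpalladacycle forms C6–C8'' and closes the seven-membered 1,3-dioxepine ring (closure by aryl–aryl bond formation across the O5–CH2–O7'' bridge). Site selectivity on the acacetin unit is fixed by the bridge: C6 is the only C–H carbon ortho to O5, while C8 and C3 cannot reach the metal without a prohibitively strained ring, and C6–H is also the most acidic arene C–H of that unit because it lies between two oxygens, which suits the deprotonative mechanism. Site selectivity on the other unit is fixed by the iodine at C8''. No stereocentre is formed; the axis arises as a racemate inside a twisted bridged biaryl. The process to suppress is reduction of the C–I bond, which the intramolecular setting and the carboxylate shuttle should outrun.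

**Step 9**
Reactants: 13 methylene-bridged biflavone (O5–CH2–O7'' acetal across the C6–C8'' bond)
Product: 14 7-(benzyloxy)-6-{2-[4-(benzyloxy)phenyl]-5,7-dimethoxy-4-oxo-4H-chromen-8-yl}-5-hydroxy-2-(4-methoxyphenyl)-4H-chromen-4-one
Conditions: TiCl4 (2.5 equiv), Et3SiH (5 equiv), CH2Cl2, −78 → −20 °C; aq. NaHCO3
Reagents that add atoms: none
Why: Proposed new method: TiCl4 should bind the C4=O/O5 pair of the acacetin unit as a six-membered chelate, as chelating Lewis acids do when they cleave 5-O-alkyl groups of flavones selectively, so that the O5–CH2 bond ionises and leaves the aryloxycarbenium ion (or its chloride adduct) on O7'', which Et3SiH reduces to the methyl ether; the closest known reaction type is the Lewis-acid/silane reductive opening of cyclic acetals of diols to hydroxy ethers, which has not been shown on diaryl formaldehyde acetals.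

**Step 10**
Reactants: 14 7-(benzyloxy)-6-{2-[4-(benzyloxy)phenyl]-5,7-dimethoxy-4-oxo-4H-chromen-8-yl}-5-hydroxy-2-(4-methoxyphenyl)-4H-chromen-4-one
Product: 15 5,7-dihydroxy-6-[5-hydroxy-2-(4-hydroxyphenyl)-7-methoxy-4-oxo-4H-chromen-8-yl]-2-(4-methoxyphenyl)-4H-chromen-4-one (CNP0290866.0)
Conditions: BCl3 (1 M in CH2Cl2, excess), C6HMe5, CH2Cl2, −78 → 0 °C; MeOH
Reagents that add atoms: none
Why: BCl3 cleaves aryl benzyl ethers at low temperature (pentamethylbenzene traps the benzyl cation) and, through its chelate with C4''=O, the 5''-O-methyl group. The 4'-O- and 7''-O-methyl groups have no neighbouring carbonyl and should remain.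

## Compound list

1 | acacetin, 5,7-dihydroxy-2-(4-methoxyphenyl)-4H-chromen-4-one | COc1ccc(-c2cc(=O)c3c(O)cc(O)cc3o2)cc1 | starting material
2 | 7-(benzyloxy)-5-hydroxy-2-(4-methoxyphenyl)-4H-chromen-4-one | COc1ccc(-c2cc(=O)c3c(O)cc(OCc4ccccc4)cc3o2)cc1 | intermediate
3 | 1-(2,4-dihydroxy-6-methoxyphenyl)ethan-1-one | CC(=O)c1c(O)cc(O)cc1OC | starting material
4 | 1-[2-hydroxy-6-methoxy-4-(methoxymethoxy)phenyl]ethan-1-one | CC(=O)c1c(O)cc(OCOC)cc1OC | intermediate
5 | 4-(benzyloxy)benzaldehyde | O=Cc1ccc(OCc2ccccc2)cc1 | starting material
6 | (E)-3-[4-(benzyloxy)phenyl]-1-[2-hydroxy-6-methoxy-4-(methoxymethoxy)phenyl]prop-2-en-1-one | COCOc1cc(O)c(C(=O)/C=C/c2ccc(OCc3ccccc3)cc2)c(OC)c1 | intermediate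
7 | 2-[4-(benzyloxy)phenyl]-5-methoxy-7-(methoxymethoxy)-4H-chromen-4-one | COCOc1cc(OC)c2c(=O)cc(-c3ccc(OCc4ccccc4)cc3)oc2c1 | intermediate (not isolated)
8 | 2-[4-(benzyloxy)phenyl]-7-hydroxy-5-methoxy-4H-chromen-4-one | COc1cc(O)cc2oc(-c3ccc(OCc4ccccc4)cc3)cc(=O)c12 | intermediate
9 | 2-[4-(benzyloxy)phenyl]-7-hydroxy-8-iodo-5-methoxy-4H-chromen-4-one | COc1cc(O)c(I)c2oc(-c3ccc(OCc4ccccc4)cc3)cc(=O)c12 | intermediate
10 | 2-[4-(benzyloxy)phenyl]-8-iodo-5-methoxy-7-[(methylsulfanyl)methoxy]-4H-chromen-4-one | COc1cc(OCSC)c(I)c2oc(-c3ccc(OCc4ccccc4)cc3)cc(=O)c12 | intermediate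
11 | 2-[4-(benzyloxy)phenyl]-7-(chloromethoxy)-8-iodo-5-methoxy-4H-chromen-4-one | COc1cc(OCCl)c(I)c2oc(-c3ccc(OCc4ccccc4)cc3)cc(=O)c12 | intermediate (not isolated)
12 | 7-(benzyloxy)-5-[({2-[4-(benzyloxy)phenyl]-8-iodo-5-methoxy-4-oxo-4H-chromen-7-yl}oxy)methoxy]-2-(4-methoxyphenyl)-4H-chromen-4-one | COc1ccc(-c2cc(=O)c3c(OCOc4cc(OC)c5c(=O)cc(-c6ccc(OCc7ccccc7)cc6)oc5c4I)cc(OCc4ccccc4)cc3o2)cc1 | intermediate
13 | methylene-bridged biflavone (C6–C8'' bond; O5–CH2–O7'' acetal; 7-OBn, 4'-OMe, 5''-OMe, 4'''-OBn; racemic) | COc1ccc(-c2cc(=O)c3c4OCOc5cc(OC)c6c(=O)cc(-c7ccc(OCc8ccccc8)cc7)oc6c5-c4c(OCc5ccccc5)cc3o2)cc1 | intermediate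
14 | 7-(benzyloxy)-6-{2-[4-(benzyloxy)phenyl]-5,7-dimethoxy-4-oxo-4H-chromen-8-yl}-5-hydroxy-2-(4-methoxyphenyl)-4H-chromen-4-one | COc1ccc(-c2cc(=O)c3c(O)c(-c4c(OC)cc(OC)c5c(=O)cc(-c6ccc(OCc7ccccc7)cc6)oc45)c(OCc4ccccc4)cc3o2)cc1 | intermediate
15 | 5,7-dihydroxy-6-[5-hydroxy-2-(4-hydroxyphenyl)-7-methoxy-4-oxo-4H-chromen-8-yl]-2-(4-methoxyphenyl)-4H-chromen-4-one | COc1ccc(-c2cc(=O)c3c(O)c(-c4c(OC)cc(O)c5c(=O)cc(-c6ccc(O)cc6)oc45)c(O)cc3o2)cc1 | target

## Step count and least certain steps

Total step count: 10. Longest linear sequence: 9 steps (3 to 15 through steps 2 to 10); step 1 prepares the second fragment.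

**Step 9 (Proposed new method).** Most likely to go wrong: ionisation at the O7''–CH2 bond in place of the O5–CH2 bond, because coordination of titanium at C4''=O also makes O7'' a fair leaving group; hydride transfer to a Lewis-acid-activated pyranone ring; or premature loss of benzyl groups. Fallback by known chemistry, from 13: acid-catalysed methanolysis of the aryl formal (HCl, MeOH/THF, reflux) should give 7-(benzyloxy)-6-{2-[4-(benzyloxy)phenyl]-7-hydroxy-5-methoxy-4-oxo-4H-chromen-8-yl}-5-hydroxy-2-(4-methoxyphenyl)-4H-chromen-4-one F1. Williamson methylation (MeI, K2CO3, acetone) of its only phenol that is not hydrogen-bonded to a carbonyl (7''-OH) returns to 14.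

**Step 8 (key step).** Most likely to go wrong: reduction of the C–I bond to C–H if palladation of the doubly flanked C6–H is slow, catalyst inhibition by iodide, or reluctance of the hindered seven-membered ring to close. Fallback that abandons the bridge: from 9, methylation (MeI, K2CO3, DMF) gives 2-[4-(benzyloxy)phenyl]-8-iodo-5,7-dimethoxy-4H-chromen-4-one F2. Miyaura borylation (B2pin2, Pd(dppf)Cl2, KOAc, dioxane) gives 2-[4-(benzyloxy)phenyl]-5,7-dimethoxy-8-(4,4,5,5-tetramethyl-1,3,2-dioxaborolan-2-yl)-4H-chromen-4-one F3. From 2, iodination directed by the free 5-OH (NIS, DMF) gives 7-(benzyloxy)-5-hydroxy-6-iodo-2-(4-methoxyphenyl)-4H-chromen-4-one F4. Suzuki–Miyaura coupling of F3 with F4 (Pd(OAc)2, SPhos, K3PO4, toluene/water) then comes back to the route at 14.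

**Step 5.** Most likely to go wrong: attack at C6 in place of C8, or a second iodination, since both carbons are ortho to the free 7-OH. Fallback that sets the iodine before the pyranone exists: from 4, iodination ortho to the hydrogen-bonded 2'-OH (NIS, or BnNMe3·ICl2 with NaHCO3) gives 1-[2-hydroxy-3-iodo-6-methoxy-4-(methoxymethoxy)phenyl]ethan-1-one F5. Claisen–Schmidt condensation with 5 gives (E)-3-[4-(benzyloxy)phenyl]-1-[2-hydroxy-3-iodo-6-methoxy-4-(methoxymethoxy)phenyl]prop-2-en-1-one F6. Oxidative cyclisation (I2, DMSO) through the phenol next to iodine gives 2-[4-(benzyloxy)phenyl]-8-iodo-5-methoxy-7-(methoxymethoxy)-4H-chromen-4-one F7, and acid methanolysis returns to 9.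

**Step 7.** Most likely to go wrong: hydrolysis of the chloromethyl ether, or slow O-alkylation of the hydrogen-bonded and hindered O5, so that the electrophile is consumed by adventitious water. Fallback with reversed roles: from 2, alkylation (NaH, ClCH2SMe, NaI, DMF) gives 7-(benzyloxy)-2-(4-methoxyphenyl)-5-[(methylsulfanyl)methoxy]-4H-chromen-4-one F8. Sulfuryl chloride gives 7-(benzyloxy)-5-(chloromethoxy)-2-(4-methoxyphenyl)-4H-chromen-4-one F9, which is treated with the potassium salt of the more acidic phenol 9 (K2CO3, DMF) to return to 12.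

**Step 10.** Most likely to go wrong: partial cleavage of a methyl ether that should stay (7''-OMe or 4'-OMe) on extended exposure, or incomplete removal of the 5''-O-methyl group. Fallback in two orthogonal operations: from 14, hydrogenolysis of the benzyl ethers (H2, 10% Pd/C, EtOAc/MeOH) gives 5,7-dihydroxy-6-[2-(4-hydroxyphenyl)-5,7-dimethoxy-4-oxo-4H-chromen-8-yl]-2-(4-methoxyphenyl)-4H-chromen-4-one F10. Chelation-selective demethylation of the 5''-O-methyl group (AlCl3, MeCN, 60 °C) then gives 15.

## Further compounds

F1 | step 9 | 7-(benzyloxy)-6-{2-[4-(benzyloxy)phenyl]-7-hydroxy-5-methoxy-4-oxo-4H-chromen-8-yl}-5-hydroxy-2-(4-methoxyphenyl)-4H-chromen-4-one | COc1ccc(-c2cc(=O)c3c(O)c(-c4c(O)cc(OC)c5c(=O)cc(-c6ccc(OCc7ccccc7)cc6)oc45)c(OCc4ccccc4)cc3o2)cc1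
F2 | step 8 | 2-[4-(benzyloxy)phenyl]-8-iodo-5,7-dimethoxy-4H-chromen-4-one | COc1cc(OC)c(I)c2oc(-c3ccc(OCc4ccccc4)cc3)cc(=O)c12
F3 | step 8 | 2-[4-(benzyloxy)phenyl]-5,7-dimethoxy-8-(4,4,5,5-tetramethyl-1,3,2-dioxaborolan-2-yl)-4H-chromen-4-one | COc1cc(OC)c(B3OC(C)(C)C(C)(C)O3)c2oc(-c3ccc(OCc4ccccc4)cc3)cc(=O)c12
F4 | step 8 | 7-(benzyloxy)-5-hydroxy-6-iodo-2-(4-methoxyphenyl)-4H-chromen-4-one | COc1ccc(-c2cc(=O)c3c(O)c(I)c(OCc4ccccc4)cc3o2)cc1
F5 | step 5 | 1-[2-hydroxy-3-iodo-6-methoxy-4-(methoxymethoxy)phenyl]ethan-1-one | CC(=O)c1c(O)c(I)c(OCOC)cc1OC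
F6 | step 5 | (E)-3-[4-(benzyloxy)phenyl]-1-[2-hydroxy-3-iodo-6-methoxy-4-(methoxymethoxy)phenyl]prop-2-en-1-one | COCOc1cc(OC)c(C(=O)/C=C/c2ccc(OCc3ccccc3)cc2)c(O)c1I
F7 | step 5 | 2-[4-(benzyloxy)phenyl]-8-iodo-5-methoxy-7-(methoxymethoxy)-4H-chromen-4-one | COCOc1cc(OC)c2c(=O)cc(-c3ccc(OCc4ccccc4)cc3)oc2c1I
F8 | step 7 | 7-(benzyloxy)-2-(4-methoxyphenyl)-5-[(methylsulfanyl)methoxy]-4H-chromen-4-one | COc1ccc(-c2cc(=O)c3c(OCSC)cc(OCc4ccccc4)cc3o2)cc1
F9 | step 7 | 7-(benzyloxy)-5-(chloromethoxy)-2-(4-methoxyphenyl)-4H-chromen-4-one | COc1ccc(-c2cc(=O)c3c(OCCl)cc(OCc4ccccc4)cc3o2)cc1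
F10 | step 10 | 5,7-dihydroxy-6-[2-(4-hydroxyphenyl)-5,7-dimethoxy-4-oxo-4H-chromen-8-yl]-2-(4-methoxyphenyl)-4H-chromen-4-one | COc1ccc(-c2cc(=O)c3c(O)c(-c4c(OC)cc(OC)c5c(=O)cc(-c6ccc(O)cc6)oc45)c(O)cc3o2)cc1
A1 | alternative 1 | 5,7-bis(benzyloxy)-6-iodo-2-(4-methoxyphenyl)-4H-chromen-4-one | COc1ccc(-c2cc(=O)c3c(OCc4ccccc4)c(I)c(OCc4ccccc4)cc3o2)cc1
A2 | alternative 1 | 5-(benzyloxy)-2-[4-(benzyloxy)phenyl]-7-methoxy-8-(4,4,5,5-tetramethyl-1,3,2-dioxaborolan-2-yl)-4H-chromen-4-one | COc1cc(OCc2ccccc2)c2c(=O)cc(-c3ccc(OCc4ccccc4)cc3)oc2c1B1OC(C)(C)C(C)(C)O1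
A3 | alternative 1 | 5,7-bis(benzyloxy)-6-{5-(benzyloxy)-2-[4-(benzyloxy)phenyl]-7-methoxy-4-oxo-4H-chromen-8-yl}-2-(4-methoxyphenyl)-4H-chromen-4-one | COc1ccc(-c2cc(=O)c3c(OCc4ccccc4)c(-c4c(OC)cc(OCc5ccccc5)c5c(=O)cc(-c6ccc(OCc7ccccc7)cc6)oc45)c(OCc4ccccc4)cc3o2)cc1
A4 | alternative 2 | 1,1'-[2',4,6'-tris(benzyloxy)-2,4'-dihydroxy-6-methoxy-[1,1'-biphenyl]-3,3'-diyl]di(ethan-1-one) | CC(=O)c1c(O)c(-c2c(OCc3ccccc3)cc(O)c(C(C)=O)c2OCc2ccccc2)c(OC)cc1OCc1ccccc1
A5 | alternative 3 | genkwanin, 5-hydroxy-2-(4-hydroxyphenyl)-7-methoxy-4H-chromen-4-one | COc1cc(O)c2c(=O)cc(-c3ccc(O)cc3)oc2c1
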